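Lactone numbering: O1, C2 (C=O), C3 (carbon bearing the veratroyloxy group), C4, C5 (carbon bearing the benzyl group), C6 (benzylic CH2).
Cuts, in retrosynthetic order: C6–C(ipso) of the phenyl ring; the ester bond between O3 and the veratroyl carbonyl; the lactone bond O1–C2; last, carboxyl carbons C2 and C6 are rejoined as the C=C of a cyclopentene.
Enabling feature: with C6 raised to a carboxyl carbon, the chain C2–C6 is a 2,4-dihydroxyglutarate. The 3,5-trans γ-lactone ring unfolds to the syn diol, so this chain is meso, and closing the C5 oxygen onto C2 or the C3 oxygen onto C6 gives mirror-image trans lactones.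
Forward order: cis-cyclopent-4-ene-1,3-diol is silylated, cleaved to the meso diacid, esterified and desilylated; the γ-lactone, the only ring built, closes in step 5; then O3 is acylated, the C6 ester is taken down to CH2I, and the phenyl ring is attached last.
Stereochemistry: the relative configuration of C3 and C5 comes with the cis diol, the absolute configuration comes from a chiral phosphoric acid in step 5, and no later step makes or breaks a bond at C3 or C5.

Key step: step 5

Assumption: the sense of induction of the phosphoric acid on this substrate cannot be predicted with confidence, so the catalyst enantiomer (both are equally available) is to be chosen by a trial run to deliver 8.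

Step 1
Reactants: 1 cis-cyclopent-4-ene-1,3-diol (meso)
Product: 2 cis-3,5-bis[(tert-butyldimethylsilyl)oxy]cyclopent-1-ene (meso)
Conditions: TBSCl (2.4 equiv), imidazole (5 equiv), DMF, 0 °C → rt
Reagents that add atoms: tert-butyldimethylsilyl chloride, CC(C)(C)[Si](C)(C)Cl
Why: Imidazole-promoted silylation of secondary alcohols is routine, it shields both hydroxyls from the oxidant of step 2, and since no C–O bond is broken the cis (meso) relationship is carried over unchanged.

Step 2
Reactants: 2 cis-3,5-bis[(tert-butyldimethylsilyl)oxy]cyclopent-1-ene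
Product: 4 (2R,4S)-2,4-bis[(tert-butyldimethylsilyl)oxy]pentanedioic acid, via bis-silyloxy pentanedial 3 (not isolated)
Conditions: RuCl3·xH2O (3 mol %), NaIO4 (4.5 equiv), MeCN/EtOAc/H2O, 0 °C → rt
Reagents that add atoms: sodium periodate (oxygen relayed through RuO4), [Na+].[O-]I(=O)(=O)=O; water, O
Why: RuO4-catalysed oxidative cleavage of a 1,2-disubstituted cycloalkene runs through the cyclic ruthenate ester and dialdehyde 3 to the diacid, secondary TBS ethers survive it, and because the mirror plane of 2 bisects the cleaved C=C bond the product can only be the meso (2R,4S) diacid.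

Step 3
Reactants: 4 (2R,4S)-2,4-bis[(tert-butyldimethylsilyl)oxy]pentanedioic acid
Product: 5 di-tert-butyl (2R,4S)-2,4-bis[(tert-butyldimethylsilyl)oxy]pentanedioate (meso)
Conditions: tert-butyl 2,2,2-trichloroacetimidate (4 equiv), CH2Cl2/cyclohexane, rt
Reagents that add atoms: tert-butyl 2,2,2-trichloroacetimidate, CC(C)(C)OC(=N)C(Cl)(Cl)Cl
Why: In this imidate esterification the acids protonate the trichloroacetimidate and are O-alkylated by the tert-butyl cation it releases, so the carbonyl groups are never activated, the α-stereocentres cannot epimerise and the silyl ethers are left alone.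

Step 4
Reactants: 5 di-tert-butyl (2R,4S)-2,4-bis[(tert-butyldimethylsilyl)oxy]pentanedioate
Product: 6 di-tert-butyl (2R,4S)-2,4-dihydroxypentanedioate (meso)
Conditions: HF·pyridine, excess pyridine, THF, 0 °C → rt; pH 7 buffer work-up
Reagents that add atoms: none
Why: Fluoride-driven cleavage of the Si–O bonds in a weakly acidic, pyridine-buffered medium frees both hydroxyls without generating an alkoxide, and together with the bulk of the tert-butyl esters this should keep the uncatalysed ring closure too slow to matter.

Step 5
Reactants: 6 di-tert-butyl (2R,4S)-2,4-dihydroxypentanedioate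
Product: 8 tert-butyl (2S,4R)-4-hydroxy-5-oxooxolane-2-carboxylate, via cyclic hemiorthoester 7 (not isolated)
Conditions: the enantiomer of 3,3'-bis(2,4,6-triisopropylphenyl)-1,1'-binaphthalene-2,2'-diyl hydrogen phosphate (10 mol %) that gives (2S,4R)-8, toluene (0.05 M), 25–40 °C
Reagents that add atoms: none
Why: Proposed new method: the phosphoric acid is expected to work bifunctionally, its P–OH hydrogen-bonding to one tert-butyl ester carbonyl while its P=O takes up the proton of the distal hydroxyl, so that the oxygen on the (S)-carbon (future O1) adds to the ester carbon attached to the (R)-carbon (future C2) and the resulting hemiorthoester 7 expels tert-butanol. The closest known reaction type is the chiral-phosphoric-acid-catalysed desymmetrising lactonisation of prochiral hydroxyalkyl malonic di-tert-butyl esters (and the lipase-mediated lactonisation of prochiral γ-hydroxy diesters), in which one hydroxyl selects between two enantiotopic esters; untested here is the choice between the two enantiotopic hydroxyl–ester pairs of a meso 1,3-diol. The single ring, the γ-lactone O1–C2–C3–C4–C5, closes in the 5-exo-trig mode. No bond at C3 or C5 is made or broken: their relative configuration is inherited from meso 6 (syn diol, hence 3,5-trans lactone), and their absolute configuration (3R and 5S in lactone numbering) is fixed only by which pair fits the chiral pocket between the two triisopropylphenyl groups of the catalyst. The step needs enantiotopic-group selectivity, a negligible uncatalysed rate and a halt after one closure; the bulky tert-butyl esters secure the second point, and the trans disposition of the remaining hydroxyl and ester, which cannot bridge the ring, secures the third and also rules out racemisation of 8 by translactonisation.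

Step 6
Reactants: 8 tert-butyl (2S,4R)-4-hydroxy-5-oxooxolane-2-carboxylate; 9 3,4-dimethoxybenzoyl chloride
Product: 10 tert-butyl (2S,4R)-4-[(3,4-dimethoxybenzoyl)oxy]-5-oxooxolane-2-carboxylate
Conditions: 9 (1.2 equiv), pyridine (3 equiv), DMAP (5 mol %), CH2Cl2, 0 °C → rt
Reagents that add atoms: 3,4-dimethoxybenzoyl chloride (9), COc1ccc(C(Cl)=O)cc1OC
Why: DMAP-catalysed acylation of a secondary α-hydroxy lactone with an aroyl chloride (nucleophilic catalysis through the acylpyridinium ion) occurs at oxygen with retention at C3, and the weak base and low temperature leave the acidic C3–H and C5–H untouched.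

Step 7
Reactants: 10 tert-butyl (2S,4R)-4-[(3,4-dimethoxybenzoyl)oxy]-5-oxooxolane-2-carboxylate
Product: 11 (2S,4R)-4-[(3,4-dimethoxybenzoyl)oxy]-5-oxooxolane-2-carboxylic acid
Conditions: TFA/CH2Cl2 (1:2), 0 °C → rt
Reagents that add atoms: none
Why: Acidolysis of the tert-butyl ester by alkyl–oxygen fission (loss of the tert-butyl cation as isobutene) spares the lactone, the aryl ester and the methyl ethers, none of which can ionise in this way, and no stereocentre is involved.

Step 8
Reactants: 11 (2S,4R)-4-[(3,4-dimethoxybenzoyl)oxy]-5-oxooxolane-2-carboxylic acid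
Product: 12 (3R,5S)-5-(hydroxymethyl)-2-oxooxolan-3-yl 3,4-dimethoxybenzoate
Conditions: BH3·SMe2 (1.3 equiv), THF, 0 °C → rt; then H2O
Reagents that add atoms: none
Why: Borane reduces a free carboxylic acid far faster than it attacks lactones or benzoate esters, a chemoselectivity long exploited on 5-oxooxolane-2-carboxylic acids, and C5 keeps its configuration because only C6 changes.

Step 9
Reactants: 12 (3R,5S)-5-(hydroxymethyl)-2-oxooxolan-3-yl 3,4-dimethoxybenzoate
Product: 13 (3R,5S)-5-(iodomethyl)-2-oxooxolan-3-yl 3,4-dimethoxybenzoate
Conditions: I2 (1.3 equiv), PPh3 (1.3 equiv), imidazole (1.5 equiv), CH2Cl2, 0 °C → rt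
Reagents that add atoms: iodine, II
Why: The Appel reaction turns the unhindered primary alcohol into its alkoxyphosphonium salt and iodide displaces Ph3P=O at C6 by SN2 under almost neutral conditions, so the esters and both stereocentres are unaffected.

Step 10
Reactants: 13 (3R,5S)-5-(iodomethyl)-2-oxooxolan-3-yl 3,4-dimethoxybenzoate; 14 iodobenzene
Product: 15 trichoderolide F, (3R,5R)-5-benzyl-2-oxooxolan-3-yl 3,4-dimethoxybenzoate
Conditions: 14 (1.5 equiv), NiBr2·dme (10 mol %), 4,4'-di-tert-butyl-2,2'-bipyridine (10 mol %), Mn powder (2 equiv), DMA, 25–40 °C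
Reagents that add atoms: iodobenzene (14), Ic1ccccc1
Why: In this nickel-catalysed reductive cross-electrophile coupling iodobenzene adds oxidatively to zerovalent nickel, the primary C6 radical released from 13 by iodine abstraction is captured by the arylnickel species and rapid reductive elimination from trivalent nickel forms the C6–C(ipso) bond, while Mn only recycles the catalyst, esters and lactones are tolerated, and C5, next to but not part of the radical centre, keeps its configuration (its descriptor changes from S to R only because the CIP rank of C6 drops).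

Compound list
1 | cis-cyclopent-4-ene-1,3-diol (meso) | O[C@@H]1C[C@H](O)C=C1 | starting material
2 | cis-3,5-bis[(tert-butyldimethylsilyl)oxy]cyclopent-1-ene (meso) | CC(C)(C)[Si](C)(C)O[C@@H]1C[C@H](O[Si](C)(C)C(C)(C)C)C=C1 | intermediate
3 | (2R,4S)-2,4-bis[(tert-butyldimethylsilyl)oxy]pentanedial (meso, formed and consumed in the flask of step 2) | O=C[C@H](O[Si](C)(C)C(C)(C)C)C[C@H](O[Si](C)(C)C(C)(C)C)C=O | intermediate
4 | (2R,4S)-2,4-bis[(tert-butyldimethylsilyl)oxy]pentanedioic acid (meso) | OC(=O)[C@H](O[Si](C)(C)C(C)(C)C)C[C@H](O[Si](C)(C)C(C)(C)C)C(=O)O | intermediate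
5 | di-tert-butyl (2R,4S)-2,4-bis[(tert-butyldimethylsilyl)oxy]pentanedioate (meso) | CC(C)(C)OC(=O)[C@H](O[Si](C)(C)C(C)(C)C)C[C@H](O[Si](C)(C)C(C)(C)C)C(=O)OC(C)(C)C | intermediate
6 | di-tert-butyl (2R,4S)-2,4-dihydroxypentanedioate (meso) | CC(C)(C)OC(=O)[C@H](O)C[C@H](O)C(=O)OC(C)(C)C | intermediate
7 | tert-butyl (2S,4R)-5-tert-butoxy-4,5-dihydroxyoxolane-2-carboxylate (hemiorthoester, C5 unassigned, formed and consumed in the flask of step 5) | O[C@@H]1C[C@@H](C(=O)OC(C)(C)C)OC1(O)OC(C)(C)C | intermediate
8 | tert-butyl (2S,4R)-4-hydroxy-5-oxooxolane-2-carboxylate (trans) | O[C@@H]1C[C@@H](C(=O)OC(C)(C)C)OC1=O | intermediate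
9 | 3,4-dimethoxybenzoyl chloride | COc1ccc(C(Cl)=O)cc1OC | starting material
10 | tert-butyl (2S,4R)-4-[(3,4-dimethoxybenzoyl)oxy]-5-oxooxolane-2-carboxylate | COc1ccc(C(=O)O[C@@H]2C[C@@H](C(=O)OC(C)(C)C)OC2=O)cc1OC | intermediate
11 | (2S,4R)-4-[(3,4-dimethoxybenzoyl)oxy]-5-oxooxolane-2-carboxylic acid | COc1ccc(C(=O)O[C@@H]2C[C@@H](C(=O)O)OC2=O)cc1OC | intermediate
12 | (3R,5S)-5-(hydroxymethyl)-2-oxooxolan-3-yl 3,4-dimethoxybenzoate | COc1ccc(C(=O)O[C@@H]2C[C@@H](CO)OC2=O)cc1OC | intermediate
13 | (3R,5S)-5-(iodomethyl)-2-oxooxolan-3-yl 3,4-dimethoxybenzoate | COc1ccc(C(=O)O[C@@H]2C[C@@H](CI)OC2=O)cc1OC | intermediate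
14 | iodobenzene | Ic1ccccc1 | starting material
15 | trichoderolide F, (3R,5R)-5-benzyl-2-oxooxolan-3-yl 3,4-dimethoxybenzoate | COc1ccc(C(=O)O[C@@H]2C[C@@H](Cc3ccccc3)OC2=O)cc1OC | target

Total step count: 10. Longest linear sequence: 10 steps (1 → 15); 9 and 14 are bought and enter in steps 6 and 10.

Steps most likely to fail

Risk 1, step 5: the catalyst may discriminate poorly between the two enantiotopic hydroxyl–ester pairs, or turnover may be so slow that acid-induced loss of tert-butyl groups competes. Because the trans lactone cannot react further, no follow-up reaction would raise the enantiomeric purity. It is to be checked on the UV-active ester 10 and raised there by recrystallisation if needed.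

The fallback sets out from diacid 4 and uses known chemistry only.
- Dehydration with DCC in CH2Cl2 should give the cis anhydride (3R,5S)-3,5-bis[(tert-butyldimethylsilyl)oxy]oxane-2,6-dione F1.
- The established cinchona-alkaloid-catalysed desymmetrising methanolysis of meso glutaric anhydrides follows (hydroquinidine anthraquinone-1,4-diyl diether, (DHQD)2AQN, or its hydroquinine pseudo-enantiomer, MeOH, Et2O, −20 °C). It places the methyl ester on the carbonyl attached to the (R)-carbon and gives (2S,4R)-2,4-bis[(tert-butyldimethylsilyl)oxy]-5-methoxy-5-oxopentanoic acid F2.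
- The free acid is capped with tert-butyl 2,2,2-trichloroacetimidate to give 1-tert-butyl 5-methyl (2S,4R)-2,4-bis[(tert-butyldimethylsilyl)oxy]pentanedioate F3.
- HF·pyridine frees 1-tert-butyl 5-methyl (2S,4R)-2,4-dihydroxypentanedioate F4.
- With PPTS in warm toluene, the hydroxyl on the (S)-carbon of F4 closes onto the far more reactive methyl ester, and the route is rejoined at 8.

The same O1–C2 bond closes the same ring. The choice between the two chain ends now rests on ester reactivity, and the absolute configuration on the anhydride opening.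

Risk 2, step 10: the lactone carboxylate sits β to C6, so reductive ring opening may occur (β-elimination from a C6–metal species, the reverse of an iodolactonisation). Hydrodehalogenation or homocoupling may also outrun the cross-coupling.

The fallback sets out from alcohol 12.
- Tf2O and 2,6-lutidine in CH2Cl2 at −78 °C give (3R,5S)-2-oxo-5-{[(trifluoromethanesulfonyl)oxy]methyl}oxolan-3-yl 3,4-dimethoxybenzoate F5.
- F5 is treated without delay with Ph2CuLi (from PhLi and CuBr·SMe2) in Et2O/THF at −78 °C.
- This polar SN2 displacement is known for 5-(sulfonyloxymethyl)butyrolactones. It forms the same C6–C(ipso) bond with no reducing metal in the flask, at a temperature where esters are inert, and arrives directly at 15.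

Risk 3, step 4: uncatalysed lactonisation may set in during fluoride treatment or work-up, which would consume 6 and bring racemic lactone into the key step. Any such material has to be removed by chromatography before step 5.

The fallback sets out from 1 and replaces silyl protection by benzyl ethers, which are removed under neutral conditions.
- NaH and BnBr in DMF give cis-3,5-bis(benzyloxy)cyclopent-1-ene F6.
- RuO4 would oxidise benzyl ethers, so the alkene is cleaved with O3 (CH2Cl2, −78 °C, then Me2S) to (2R,4S)-2,4-bis(benzyloxy)pentanedial F7.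
- F7 is taken on at once by Pinnick oxidation (NaClO2, NaH2PO4, 2-methyl-2-butene, t-BuOH/H2O) to (2R,4S)-2,4-bis(benzyloxy)pentanedioic acid F8.
- tert-Butyl 2,2,2-trichloroacetimidate gives di-tert-butyl (2R,4S)-2,4-bis(benzyloxy)pentanedioate F9.
- Hydrogenolysis (H2, Pd/C, EtOAc, rt) releases 6 with neither acid nor base present.

Further compounds
F1 | step 5 | (3R,5S)-3,5-bis[(tert-butyldimethylsilyl)oxy]oxane-2,6-dione (meso, cis) | O=C1[C@H](O[Si](C)(C)C(C)(C)C)C[C@H](O[Si](C)(C)C(C)(C)C)C(=O)O1
F2 | step 5 | (2S,4R)-2,4-bis[(tert-butyldimethylsilyl)oxy]-5-methoxy-5-oxopentanoic acid | COC(=O)[C@H](O[Si](C)(C)C(C)(C)C)C[C@H](O[Si](C)(C)C(C)(C)C)C(=O)O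
F3 | step 5 | 1-tert-butyl 5-methyl (2S,4R)-2,4-bis[(tert-butyldimethylsilyl)oxy]pentanedioate | COC(=O)[C@H](O[Si](C)(C)C(C)(C)C)C[C@H](O[Si](C)(C)C(C)(C)C)C(=O)OC(C)(C)C
F4 | step 5 | 1-tert-butyl 5-methyl (2S,4R)-2,4-dihydroxypentanedioate | COC(=O)[C@H](O)C[C@H](O)C(=O)OC(C)(C)C
F5 | step 10 | (3R,5S)-2-oxo-5-{[(trifluoromethanesulfonyl)oxy]methyl}oxolan-3-yl 3,4-dimethoxybenzoate | COc1ccc(C(=O)O[C@@H]2C[C@@H](COS(=O)(=O)C(F)(F)F)OC2=O)cc1OC
F6 | step 4 | cis-3,5-bis(benzyloxy)cyclopent-1-ene (meso) | c1ccccc1CO[C@@H]1C[C@H](OCc2ccccc2)C=C1
F7 | step 4 | (2R,4S)-2,4-bis(benzyloxy)pentanedial (meso) | O=C[C@H](OCc1ccccc1)C[C@H](OCc1ccccc1)C=O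
F8 | step 4 | (2R,4S)-2,4-bis(benzyloxy)pentanedioic acid (meso) | OC(=O)[C@H](OCc1ccccc1)C[C@H](OCc1ccccc1)C(=O)O
F9 | step 4 | di-tert-butyl (2R,4S)-2,4-bis(benzyloxy)pentanedioate (meso) | CC(C)(C)OC(=O)[C@H](OCc1ccccc1)C[C@H](OCc1ccccc1)C(=O)OC(C)(C)C
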